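The numbers in the tables stem from a simulated flask on assumed constants; noise was put on by code.

The vessel is a closed, stirred, isothermal flask in which a single-handed free catalyst couples a racemic substrate with the coupling partner. Two earlier runs stand beside it.

| setting | grey | red | flask |
|---|---|---|---|
| left-handed substrate | 1.4 M | 1 M | 1.0 M |
| right-handed substrate | 1.4 M | 1 M | 1.0 M |
| coupling partner | 0.80 equiv | 0.80 equiv | 0.800 equiv |
| free catalyst | 1 mol% | 1 mol% | 1 mol% |
| added ligand | 11 mM | 16 mM | 11 mM |
| remark | run made earlier | run made earlier |  |
| time |  |  | 5.0 min |

| run | time / min | left-handed product / % | right-handed product / % |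
|---|---|---|---|
| grey | 1.33 | 3.1 | 1.1 |
| grey | 2.50 | 7.7 | 2.4 |
| grey | 4.00 | 11.2 | 3.7 |
| grey | 5.00 | 12.9 | 3.8 |
| red | 1.33 | 3.0 | 0 |
| red | 2.50 | 6.7 | 1.4 |
| red | 4.00 | 8.3 | 0.8 |
| red | 5.00 | 9.4 | 1.2 |

(readings scatter by 1 percentage point)

- excess of left-handed product over right-handed product in the product at 6.0 s
- excess of left-handed product over right-handed product in the product at 5.0 min
- part of the left-handed substrate and right-handed substrate charged together that has reacted at 5.0 min

- free catalyst is single-handed; left-handed substrate and right-handed substrate are mirror images of each other, charged as a racemate, each of them at the stated concentration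
- an excess is the difference of the two amounts in percent of their sum
- an excess is below zero if the other one leads

What do you read from the runs? The sum of left-handed product over the sum of right-handed product across each run's readings: 3.17 in grey and 8.06 in red. At this low conversion, each is a reading of the selectivity factor.

How firm is the red ratio? Soft. Its right-handed sum is 3.40%, and that sum of four readings scatters by 2 percentage points, standard deviation.

Which run speaks for the flask? Neither. The flask takes its substrate concentrations from red and its c(added ligand) from grey, and the two runs differ in both settings, so the readings cannot separate them.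

So what do you carry? The bracketed product ratio, the geometric mean of the two run ratios, 5.06. I take the geometric mean because a ratio of rates moves by factors. The rule (ratio − 1)/(ratio + 1) turns it into my excess of 67.0% for 5.0 min.

And at 6.0 s? The earliest reading is at 1.33 min, so the runs cannot reach that time. I carry the same ratio for the excess at that early time, on weak ground. For the part reacted at 5.0 min, I expect a value between the product totals read at that time in red, 10.6%, and in grey, 16.7%.

The forecast gives an excess of 64% at 6.0 s, an excess of 61% at 5.0 min and 12.3% reacted at 5.0 min, holding that “kR comes almost entirely from unligated catalyst”. My excess of 67.0% is higher than its figure at 5.0 min and higher than its figure at 6.0 s.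

The flask gives an excess of 55.5% at 6.0 s, an excess of 68.6% at 5.0 min and 13.1% reacted at 5.0 min.

    left-handed substrate ⇌ right-handed substrate (k = 0.00140 s⁻¹)
    free catalyst + right-handed substrate ⇌ catalyst intermediate B (K = 3.10 M⁻¹, k = 4.30 M⁻¹ s⁻¹)
    free catalyst + left-handed substrate ⇌ catalyst intermediate A (K = 11.0 M⁻¹, k = 1.10 M⁻¹ s⁻¹)
    free catalyst → spent catalyst (k = 0.00750 s⁻¹)
    coupling partner + catalyst intermediate B → free catalyst + right-handed product (k = 0.0610 M⁻¹ s⁻¹)
    free catalyst + added ligand ⇌ idle complex, settled at all times (K = 32.0 M⁻¹)
    coupling partner + catalyst intermediate A → free catalyst + left-handed product (k = 0.280 M⁻¹ s⁻¹)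

Removing the joining of free catalyst and added ligand leaves the excess at 5.0 min practically unmoved in this flask. The flask's product ratio at 5.0 min is 5.37, set beside my bracketed 5.06. The neighbour charged with 0.6 mol% of free catalyst has 8.38% reacted at 5.0 min, and its product ratio at that time, set beside 5.06 too, is 5.29, an excess of 68.2%.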